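**Retrosynthetic overview**

- Feature: the oxolane carries its two carbon substituents cis on C3 and C4 (lignan C8 and C8'). The exocyclic carbons C7 (ArCHOH) and C7' (ArCH2) sit 1,4 to each other at different oxidation levels, so C7, C8, C8' and C7' are the four carbons of a cyclobutanone (C7 as C=O, C7' as CH-aryl) cis-fused to the oxolane.
- Disconnections, backwards: O-benzyl hydrogenolysis; C7 carbinol from the aryl ketone by reagent-controlled reduction; the ketone and C7'H2 from strain-release cleavage of the C7–C7' bond of a 6,7-diaryl-3-oxabicyclo[3.2.0]heptan-6-ol; the C7–aryl bond from an arylcerium and the cyclobutanone; the cyclobutanone from a keteniminium–alkene [2+2] of a guaiacylacetamide with 2,5-dihydrofuran.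
- Ring order: the oxolane is bought as 2,5-dihydrofuran, the cyclobutane is fused onto it (step 3) and cut open again at C7–C7' (step 5), so only the oxolane remains.
- Stereochemistry: C8/C8' (cis and absolute) come from the [2+2] with a C2-symmetric pyrrolidine auxiliary; C7 comes from a Corey–Bakshi–Shibata reduction.

Key step: step 3

Assumption: the (2R,5R) auxiliary is taken to give the (1S,5R) ring fusion of 8; if the cycloaddition favours the antipode, commercial (2S,5S)-2,5-dimethylpyrrolidine is used in step 2 and nothing else changes.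
Remark: C7 of 7 and the carbinol carbon C6 of 12 carry no descriptor, because either epimer serves and both centres are erased in step 5.

**Route**

Step 1
Reactants: 1 [4-(benzyloxy)-3-methoxyphenyl]acetic acid
Product: 2 [4-(benzyloxy)-3-methoxyphenyl]acetyl chloride
Conditions: (COCl)2, DMF (cat.), CH2Cl2, 0 °C to rt; volatiles removed, crude used directly
Reagents that add atoms: oxalyl chloride, ClC(=O)C(=O)Cl
Why: Acid chloride formation under Vilsmeier-type catalysis is mild enough for the aryl benzyl ether and should give an acylating agent strong enough for the hindered amine of step 2.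

Step 2
Reactants: 2 [4-(benzyloxy)-3-methoxyphenyl]acetyl chloride; 3 (2R,5R)-2,5-dimethylpyrrolidine
Product: 4 2-[4-(benzyloxy)-3-methoxyphenyl]-1-[(2R,5R)-2,5-dimethylpyrrolidin-1-yl]ethan-1-one
Conditions: Et3N, DMAP (cat.), CH2Cl2, 0 °C to rt
Reagents that add atoms: none
Why: Schotten–Baumann-type N-acylation of the secondary amine by the acid chloride should proceed without touching the two auxiliary stereocentres, and the C2 symmetry of the amine makes the two amide rotamers identical.

Step 3
Reactants: 4 2-[4-(benzyloxy)-3-methoxyphenyl]-1-[(2R,5R)-2,5-dimethylpyrrolidin-1-yl]ethan-1-one; 5 2,5-dihydrofuran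
Product: 8 (1S,5R,7R)-7-[4-(benzyloxy)-3-methoxyphenyl]-3-oxabicyclo[3.2.0]heptan-6-one, via keteniminium triflate 6 (not isolated), via cyclobutaniminium triflate 7 (not isolated)
Conditions: Tf2O (added last, slowly), 2,4,6-collidine, 5 (5 equiv), ClCH2CH2Cl, −20 °C to 60 °C; then H2O, 60 °C; then Et3N (cat.), CH2Cl2, rt
Reagents that add atoms: water, O
Why: O-Triflation of amide 4 and loss of triflic acid to collidine should give the allene-like keteniminium 6, whose electrophilic central carbon is attacked by the C3=C4 π bond of 5; the developing secondary cation then collapses onto the enamine carbon to give cyclobutaniminium 7, which water hydrolyses to ketone 8 with release of the auxiliary (keteniminium–alkene [2+2] cycloaddition with a chiral pyrrolidine auxiliary, the iminium counterpart of the ketene–alkene cycloaddition). The cyclobutane is the only ring closed, by an asynchronous formal [2+2] annulation in which both new σ bonds (C5–C6 and C1–C7) reach the same face of the alkene before any bond rotation, so the four-membered ring is necessarily cis-fused to the oxolane. C1 and C5 (lignan C8' and C8) are set together: their relative configuration follows from the ring fusion, and their absolute configuration from the auxiliary, because the alkene must approach on the hydrogen side of the CH(aryl) terminus, where one of the two ring methyl groups disfavours one of the two enantiomeric alkene orientations. C7 is epimerisable and the catalytic base should converge it on the exo-aryl epimer; it is erased in step 5 in any case, whereas C5 cannot invert because a trans ring fusion is prohibitively strained, and C1 is not acidic. The step needs enantioface discrimination (from the auxiliary) and preference of Tf2O for the amide oxygen over the ether oxygen (from the far higher nucleophilicity of the amide and the slow, cold addition of Tf2O); no regiochemical question arises because the alkene is symmetrical and is used in excess.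

Step 4
Reactants: 8 (1S,5R,7R)-7-[4-(benzyloxy)-3-methoxyphenyl]-3-oxabicyclo[3.2.0]heptan-6-one; 9 1-(benzyloxy)-4-bromo-2-methoxybenzene
Product: 12 (1S,5R,7R)-6,7-bis[4-(benzyloxy)-3-methoxyphenyl]-3-oxabicyclo[3.2.0]heptan-6-ol, via aryllithium 10 (not isolated), via arylcerium dichloride 11 (not isolated)
Conditions: 9, n-BuLi, THF, −78 °C; anhydrous CeCl3, THF, −78 °C; then 8, −78 °C; H2O quench
Reagents that add atoms: none
Why: Bromine–lithium exchange followed by transmetalation to trivalent cerium should give a weakly basic, oxophilic aryl nucleophile that adds 1,2 to the strained, easily enolised α-aryl cyclobutanone instead of deprotonating it (organocerium carbonyl addition), and the new carbinol centre may form as either epimer since the next step destroys it.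

Step 5
Reactants: 12 (1S,5R,7R)-6,7-bis[4-(benzyloxy)-3-methoxyphenyl]-3-oxabicyclo[3.2.0]heptan-6-ol
Product: 15 [(3R,4S)-4-{[4-(benzyloxy)-3-methoxyphenyl]methyl}oxolan-3-yl][4-(benzyloxy)-3-methoxyphenyl]methanone, via alkoxy radical 13 (not isolated), via benzylic radical 14 (not isolated)
Conditions: [Ir(dF(CF3)ppy)2(5,5'-d(CF3)bpy)]PF6 (2 mol %), 2,4,6-collidine, PhSH (25 mol %), CH2Cl2 (degassed), blue LEDs, rt
Reagents that add atoms: none
Why: This is a photocatalytic proton-coupled electron transfer ring opening of a 1-aryl cycloalkanol, in which the excited trivalent iridium complex oxidises an electron-rich arene, collidine-assisted PCET gives alkoxy radical 13, β-scission cuts the strained C6–C7 bond toward the stabilised secondary benzylic radical 14 in preference to C5–C6, and thiophenol returns a hydrogen atom, all under near-neutral conditions that should leave the cis, epimerisable C3 centre and C4 untouched.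

Step 6
Reactants: 15 [(3R,4S)-4-{[4-(benzyloxy)-3-methoxyphenyl]methyl}oxolan-3-yl][4-(benzyloxy)-3-methoxyphenyl]methanone
Product: 16 (S)-[(3R,4S)-4-{[4-(benzyloxy)-3-methoxyphenyl]methyl}oxolan-3-yl][4-(benzyloxy)-3-methoxyphenyl]methanol
Conditions: (R)-2-methyl-CBS-oxazaborolidine (20 mol %), BH3·SMe2, THF, −20 °C; then MeOH
Reagents that add atoms: none
Why: In this Corey–Bakshi–Shibata reduction the aryl group should act as the large substituent, so the (R)-catalyst delivers hydride to the face that gives the (S)-carbinol (the sense in which it gives (S)-1-phenylethanol from acetophenone), with reagent control set against the bias of the adjacent C3 centre and a non-basic medium that does not epimerise C3.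

Step 7
Reactants: 16 (S)-[(3R,4S)-4-{[4-(benzyloxy)-3-methoxyphenyl]methyl}oxolan-3-yl][4-(benzyloxy)-3-methoxyphenyl]methanol
Product: 17 4-[(S)-hydroxy{(3R,4S)-4-[(4-hydroxy-3-methoxyphenyl)methyl]oxolan-3-yl}methyl]-2-methoxyphenol (CNP0234428.2)
Conditions: H2 (1 atm), Pd/C (10 wt % Pd), EtOAc, rt, stopped as soon as both benzyl ethers are cleaved
Reagents that add atoms: none
Why: Catalytic hydrogenolysis of aryl benzyl ethers in neutral ethyl acetate is much faster than C–O hydrogenolysis of a secondary benzylic alcohol in the absence of acid, so a monitored reaction should give the bis-phenol with the C7 hydroxyl and all three stereocentres intact.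

**Compound list**

1 | [4-(benzyloxy)-3-methoxyphenyl]acetic acid | COc1cc(CC(=O)O)ccc1OCc1ccccc1 | starting material
2 | [4-(benzyloxy)-3-methoxyphenyl]acetyl chloride | COc1cc(CC(=O)Cl)ccc1OCc1ccccc1 | intermediate
3 | (2R,5R)-2,5-dimethylpyrrolidine | C[C@@H]1CC[C@H](N1)C | starting material
4 | 2-[4-(benzyloxy)-3-methoxyphenyl]-1-[(2R,5R)-2,5-dimethylpyrrolidin-1-yl]ethan-1-one | COc1cc(CC(=O)N2[C@H](C)CC[C@H]2C)ccc1OCc1ccccc1 | intermediate
5 | 2,5-dihydrofuran | C1C=CCO1 | starting material
6 | keteniminium triflate: (2R,5R)-1-{2-[4-(benzyloxy)-3-methoxyphenyl]ethenylidene}-2,5-dimethylpyrrolidin-1-ium trifluoromethanesulfonate | COc1cc(C=C=[N+]2[C@H](C)CC[C@H]2C)ccc1OCc1ccccc1.[O-]S(=O)(=O)C(F)(F)F | intermediate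
7 | cyclobutaniminium triflate: (2R,5R)-1-{7-[4-(benzyloxy)-3-methoxyphenyl]-3-oxabicyclo[3.2.0]heptan-6-ylidene}-2,5-dimethylpyrrolidin-1-ium trifluoromethanesulfonate, cis ring fusion in the same sense as 8, C7 unassigned | COc1cc(C3[C@@H]2COC[C@@H]2C3=[N+]4[C@H](C)CC[C@H]4C)ccc1OCc1ccccc1.[O-]S(=O)(=O)C(F)(F)F | intermediate
8 | (1S,5R,7R)-7-[4-(benzyloxy)-3-methoxyphenyl]-3-oxabicyclo[3.2.0]heptan-6-one (cis-fused, aryl exo) | COc1cc([C@H]3[C@@H]2COC[C@@H]2C3=O)ccc1OCc1ccccc1 | intermediate
9 | 1-(benzyloxy)-4-bromo-2-methoxybenzene | COc1cc(Br)ccc1OCc1ccccc1 | starting material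
10 | [4-(benzyloxy)-3-methoxyphenyl]lithium | COc1cc([Li])ccc1OCc1ccccc1 | intermediate
11 | [4-(benzyloxy)-3-methoxyphenyl]cerium dichloride (trivalent cerium) | COc1cc([Ce](Cl)Cl)ccc1OCc1ccccc1 | intermediate
12 | (1S,5R,7R)-6,7-bis[4-(benzyloxy)-3-methoxyphenyl]-3-oxabicyclo[3.2.0]heptan-6-ol, C6 unassigned | COc1cc([C@H]3[C@@H]2COC[C@@H]2C3(O)c2ccc(OCc4ccccc4)c(OC)c2)ccc1OCc1ccccc1 | intermediate
13 | alkoxy radical of 12 (oxygen-centred radical at C6) | COc1cc([C@H]3[C@@H]2COC[C@@H]2C3([O])c2ccc(OCc4ccccc4)c(OC)c2)ccc1OCc1ccccc1 | intermediate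
14 | ring-opened benzylic radical: (3R,4S)-3-aroyl-oxolan-4-yl(aryl)methyl radical | COc1cc([CH][C@@H]2COC[C@@H]2C(=O)c2ccc(OCc3ccccc3)c(OC)c2)ccc1OCc1ccccc1 | intermediate
15 | [(3R,4S)-4-{[4-(benzyloxy)-3-methoxyphenyl]methyl}oxolan-3-yl][4-(benzyloxy)-3-methoxyphenyl]methanone (cis) | COc1cc(C[C@@H]2COC[C@@H]2C(=O)c2ccc(OCc3ccccc3)c(OC)c2)ccc1OCc1ccccc1 | intermediate
16 | (S)-[(3R,4S)-4-{[4-(benzyloxy)-3-methoxyphenyl]methyl}oxolan-3-yl][4-(benzyloxy)-3-methoxyphenyl]methanol | COc1cc(C[C@@H]2COC[C@@H]2[C@H](O)c2ccc(OCc3ccccc3)c(OC)c2)ccc1OCc1ccccc1 | intermediate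
17 | 4-[(S)-hydroxy{(3R,4S)-4-[(4-hydroxy-3-methoxyphenyl)methyl]oxolan-3-yl}methyl]-2-methoxyphenol | COc1cc(C[C@@H]2COC[C@@H]2[C@H](O)c2ccc(O)c(OC)c2)ccc1O | target

**Step count**

Total: 7 steps. Longest linear sequence: 7 steps (from acid 1; amine 3, alkene 5 and bromide 9 are bought).

**Steps most likely to fail**

1. Step 3. The auxiliary may discriminate the two alkene orientations only weakly, and the keteniminium may be lost to Friedel–Crafts attack by the electron-rich arene or to cationic oligomerisation of the dihydrofuran. The fallback sets out from 2,5-dihydrofuran 5 and comes back at cyclobutanone 8. Dichloroketene F1, generated in the flask from trichloroacetyl chloride and Zn–Cu couple in Et2O/DME, should add to 5 in a ketene–alkene [2+2] cycloaddition to give racemic cis-fused 7,7-dichloro-3-oxabicyclo[3.2.0]heptan-6-one F2. Zinc in acetic acid should remove both chlorines to give racemic 3-oxabicyclo[3.2.0]heptan-6-one F3. Palladium-catalysed ketone α-arylation of F3 at its only methylene α-carbon with bromide 9 (Pd2(dba)3 as the zerovalent palladium source, P(t-Bu)3, K3PO4, toluene) should give racemic 8. Preparative chromatography on a chiral stationary phase then separates 8 from its antipode, the (1R,5S,7S)-ketone F4.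

2. Step 5. Back electron transfer may outrun ring opening, scission may go toward the ring carbon C5, or the centre next to the new ketone may epimerise from cis to trans. The fallback sets out from cyclobutanone 8, bypasses step 4 as well, and comes back at ketone 15. Baeyer–Villiger oxidation of 8 (m-CPBA, NaHCO3, CH2Cl2, 0 °C), with the benzylic C7 migrating with retention, should give the cis-fused lactone (3R,3aS,6aR)-3-[4-(benzyloxy)-3-methoxyphenyl]tetrahydro-1H,3H-furo[3,4-c]furan-1-one F5. Ionic hydrogenolysis of its benzylic C–O bond (Et3SiH, BF3·OEt2, CH2Cl2, 0 °C) should give (3R,4S)-4-{[4-(benzyloxy)-3-methoxyphenyl]methyl}oxolane-3-carboxylic acid F6. Amidation (MeNHOMe·HCl, EDC·HCl, i-Pr2NEt, CH2Cl2) should give the Weinreb amide (3R,4S)-4-{[4-(benzyloxy)-3-methoxyphenyl]methyl}-N-methoxy-N-methyloxolane-3-carboxamide F7. Aryllithium 10 at −78 °C should add once to F7 (Weinreb ketone synthesis) and give 15.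

3. Step 6. Facial selectivity at the carbonyl may be poor if the adjacent ring stereocentre opposes the catalyst, and the α-branched alkyl side narrows the size difference the catalyst reads. The fallback sets out from ketone 15 and comes back at alcohol 16. Reduction without a chiral reagent under Luche conditions (NaBH4, CeCl3·7H2O, MeOH, −40 °C) should give both carbinol epimers, which are separated. The (7R)-carbinol epimer F8 is inverted by a Mitsunobu reaction (4-nitrobenzoic acid, PPh3, DIAD, toluene, 0 °C) to the (7S)-4-nitrobenzoate F9, and methanolysis of F9 (K2CO3, MeOH) should return 16.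

**Further compounds**

F1 | step 3 | dichloroketene | ClC(Cl)=C=O
F2 | step 3 | cis-7,7-dichloro-3-oxabicyclo[3.2.0]heptan-6-one (racemate, one enantiomer drawn) | ClC1(Cl)[C@@H]2COC[C@@H]2C1=O
F3 | step 3 | cis-3-oxabicyclo[3.2.0]heptan-6-one (racemate, one enantiomer drawn) | C1[C@@H]2COC[C@@H]2C1=O
F4 | step 3 | (1R,5S,7S)-7-[4-(benzyloxy)-3-methoxyphenyl]-3-oxabicyclo[3.2.0]heptan-6-one (antipode of 8) | COc1cc([C@@H]3[C@H]2COC[C@H]2C3=O)ccc1OCc1ccccc1
F5 | step 5 | (3R,3aS,6aR)-3-[4-(benzyloxy)-3-methoxyphenyl]tetrahydro-1H,3H-furo[3,4-c]furan-1-one | COc1cc([C@H]3[C@@H]2COC[C@@H]2C(=O)O3)ccc1OCc1ccccc1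
F6 | step 5 | (3R,4S)-4-{[4-(benzyloxy)-3-methoxyphenyl]methyl}oxolane-3-carboxylic acid | COc1cc(C[C@@H]2COC[C@@H]2C(=O)O)ccc1OCc1ccccc1
F7 | step 5 | (3R,4S)-4-{[4-(benzyloxy)-3-methoxyphenyl]methyl}-N-methoxy-N-methyloxolane-3-carboxamide | COc1cc(C[C@@H]2COC[C@@H]2C(=O)N(C)OC)ccc1OCc1ccccc1
F8 | step 6 | (R)-[(3R,4S)-4-{[4-(benzyloxy)-3-methoxyphenyl]methyl}oxolan-3-yl][4-(benzyloxy)-3-methoxyphenyl]methanol | COc1cc(C[C@@H]2COC[C@@H]2[C@@H](O)c2ccc(OCc3ccccc3)c(OC)c2)ccc1OCc1ccccc1
F9 | step 6 | (S)-[(3R,4S)-4-{[4-(benzyloxy)-3-methoxyphenyl]methyl}oxolan-3-yl][4-(benzyloxy)-3-methoxyphenyl]methyl 4-nitrobenzoate | COc1cc(C[C@@H]2COC[C@@H]2[C@H](OC(=O)c2ccc(cc2)[N+](=O)[O-])c2ccc(OCc3ccccc3)c(OC)c2)ccc1OCc1ccccc1
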